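At the reading, 10 h after the start, what has become of a portion of starting material depends on how long it sat in the flask and how much activator it met there. Ring percentages rise at a similar pace in the earlier runs, 12.2% after 2.00 h in spring, 10.9% after 2.50 h in winter and 16.7% after 3.00 h in autumn, which at this one activator charge reads as at most first order in starting material. Activator, 0.12 M in winter against 0.20 M of starting material, is no large excess, so hours are counted here with its charge as a weight.

| flask | starting material | activator | remark | time |
|---|---|---|---|---|
| autumn | 0.10 M | 0.12 M | run made earlier |  |
| spring | 0.050 M | 0.12 M | run made earlier |  |
| winter | 0.20 M | 0.12 M | run made earlier |  |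
| north-west | 0.10 M (fed, over 4.0 h) | 0.120 M | all else is in the flask from the start; the feed brings no volume worth counting | 10 h |
| north | 0.10 M | 0.120 M (fed, over 25 min) | all else is in the flask from the start; the feed brings no volume worth counting | 10 h |
| south-east | 0.10 M | 0.120 M (fed, over 4.0 h) | all else is in the flask from the start; the feed brings no volume worth counting | 10 h |
| south-west | 0.10 M | 0.120 M | everything together at the start | 10 h |

| run | time / h | ring / % |
|---|---|---|
| autumn | 0.500 | 2.9 |
| autumn | 1.50 | 7.8 |
| autumn | 3.00 | 16.7 |
| autumn | 4.00 | 18.5 |
| autumn | 6.00 | 22.1 |
| spring | 2.00 | 12.2 |
| spring | 4.00 | 21.1 |
| spring | 6.00 | 25.3 |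
| spring | 8.00 | 25.6 |
| spring | 10.0 | 29.0 |
| winter | 0.833 | 2.8 |
| winter | 2.50 | 10.9 |
| winter | 5.00 | 15.2 |
| winter | 8.00 | 19.4 |
| winter | 10.0 | 18.1 |

(scatter of a reading: 1 percentage point)

1. the flask with the highest amount of ring, in percent of the starting material charged ("all alike" if they lie within 1.5 percentage points) (north-west / north / south-east / south-west / all alike)
2. final ring, as a percentage of the starting material charged, in north-west
3. final ring, as a percentage of the starting material charged, in north
4. final ring, as a percentage of the starting material charged, in south-east
5. final ring, as a percentage of the starting material charged, in south-west

- the earlier runs were read with a standard deviation of 1 percentage point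

The count used here is full-charge hours: hours in the flask, minus half the feed time for the average delay, times the share of the activator charge. A feed over 4.0 h of either species gives 8.00 h, the quick feed 9.79 h.

Autumn stops too early to be read there, but spring has half its charge and winter twice its charge, so their mean stands in: 22.5% at 8.00 h, 23.5% at 10.0 h. A slow feed should then cost 1.1 points, less than the margin of 1.5 points, so this reckoning puts the flasks level.

But that cost carries a scatter of about 1 point, and the stall in the runs may mean that late portions meet less activator. Against this, a flask fed with starting material starts with a low amount of it. The spring readings ended above winter, by 5.4 points for each halving of the charge. The two doubts pull opposite ways, so the estimate stands.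

The forecast differs. It named south-west, with 17.5% in north-west, 24% in north, 23% in south-east and 24.5% in south-west, arguing “late material meets dying activator”.

The flasks give all alike: north-west 23.9%, north 24.4%, south-east 23.5%, south-west 24.5%.

    starting material + activator → activated form (k = 2.76 × 10⁻⁴ L mol⁻¹ s⁻¹)
    activated form → ring (k = 5.46 × 10⁻⁴ s⁻¹)
    starting material + activated form → open dimer (k = 0.00183 L mol⁻¹ s⁻¹)
    activator + ring → over-reaction product (k = 3.69 × 10⁻⁴ L mol⁻¹ s⁻¹)

The forecast and the flask part on north-west, by 6.4 points. The 8.00 h count cost north-west 0.60 points and south-east 1.00 point against south-west. In north, half of the turnover up to the reading from starting material and activator to activated form is done by 3.11 h, and that from activator and ring to over-reaction product by 5.74 h, later.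

A neighbour like north with 0.030 M of activator, a quarter of the charge, counts 2.45 h, and the autumn run read at that hour gives about 13.4%. The computed flask holds 11.2%.

Readings and results were generated by integration with made-up constants.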